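**Retrosynthetic overview**
- The lactone C–O bond is cut last: target ⇒ open-chain hydroxypropyl enol-dienone, closed by oxidative lactonisation onto the free enol OH next to the gem-diprenyl carbon.
- The quaternary gem-diprenyl carbon ⇒ double C-prenylation (alkylative dearomatisation) of a fully substituted acylphloroglucinol at its only free ring carbon.
- Key disconnection: the ring–CH(Ph) bond ⇒ acylphloroglucinol + cinnamaldehyde by an intermolecular amine-catalysed asymmetric Michael addition, which sets the 4S centre.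
- Acylphloroglucinol ⇒ phloroglucinol + (R)-2-methylbutanoyl chloride (Friedel–Crafts); the (R)-acid comes from an Evans methylation of an N-butanoyl oxazolidinone.
- Ring order: the six-membered carbocycle is bought as the aromatic ring and dearomatised late; the pyranone (lactone) ring is formed in the final step.

Assumption: the SMILES is read as (4S) at the benzylic lactone carbon and (2R) in the 2-methylbutanoyl group; (R)-2-methylbutanoic acid is treated as too expensive to buy and is made from cheap materials.

**Route**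

Step 1
Reactants: 1 (4R)-4-benzyl-1,3-oxazolidin-2-one; 2 butanoyl chloride
Product: 3 (4R)-4-benzyl-3-butanoyl-1,3-oxazolidin-2-one
Conditions: n-BuLi, THF, −78 °C; then 2, −78 → 0 °C
Reagents that add atoms: none
Why: N-acylation of the lithiated oxazolidinone by the acid chloride (imide formation) is fast and clean at low temperature and leaves the auxiliary stereocentre untouched.

Step 2
Reactants: 3 (4R)-4-benzyl-3-butanoyl-1,3-oxazolidin-2-one
Product: 4 (4R)-4-benzyl-3-[(2R)-2-methylbutanoyl]-1,3-oxazolidin-2-one
Conditions: NaN(SiMe3)2, THF, −78 °C; MeI, −78 → −40 °C; chromatography or crystallisation to a single diastereomer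
Reagents that add atoms: iodomethane, CI
Why: Evans asymmetric alkylation, in which the chelated Z-sodium enolate is methylated on the face opposite the benzyl group, which for the (R)-auxiliary gives the (R)-configured 2-methylbutanoyl centre (about 10:1 crude, one diastereomer after purification).

Step 3
Reactants: 4 (4R)-4-benzyl-3-[(2R)-2-methylbutanoyl]-1,3-oxazolidin-2-one
Product: 5 (2R)-2-methylbutanoic acid
Conditions: LiOH·H2O, 30% H2O2, THF/H2O (3:1), 0 °C; then Na2SO3 (aq); then HCl (aq) to pH 2, extraction
Reagents that add atoms: hydrogen peroxide, OO (as LiOOH; one oxygen stays as the carboxyl OH)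
Why: Hydroperoxide attacks the exocyclic imide carbonyl selectively (LiOOH auxiliary cleavage), releasing the acid without epimerisation and returning the auxiliary for reuse.

Step 4
Reactants: 5 (2R)-2-methylbutanoic acid
Product: 6 (2R)-2-methylbutanoyl chloride
Conditions: (COCl)2, DMF (cat.), CH2Cl2, 0 °C → rt; used as a solution
Reagents that add atoms: oxalyl chloride, ClC(=O)C(=O)Cl
Why: Vilsmeier-type activation with oxalyl chloride and catalytic DMF gives the acid chloride under base-free conditions, so no ketene forms and the α-centre is kept.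

Step 5
Reactants: 6 (2R)-2-methylbutanoyl chloride; 7 phloroglucinol
Product: 8 (2R)-2-methyl-1-(2,4,6-trihydroxyphenyl)butan-1-one
Conditions: AlCl3 (3.5 equiv), CH2Cl2/MeNO2, 0 °C → rt; then ice, HCl (aq)
Reagents that add atoms: none
Why: Friedel–Crafts C-acylation of the symmetrical triphenol gives one regioisomer and stops at the mono-ketone because the chelated acyl group deactivates the ring, and at or below room temperature the α-stereocentre is expected to survive (ee checked by chiral HPLC here).

Step 6
Reactants: 8 (2R)-2-methyl-1-(2,4,6-trihydroxyphenyl)butan-1-one; 9 (E)-cinnamaldehyde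
Product: 11 (2R)-1-{2,4,6-trihydroxy-3-[(1S)-3-hydroxy-1-phenylpropyl]phenyl}-2-methylbutan-1-one, via Michael adduct aldehyde 10 (not isolated)
Conditions: (S)-2-[diphenyl(trimethylsilyloxy)methyl]pyrrolidine (20 mol%), PhCO2H (20 mol%), CH2Cl2/THF, 0 °C → rt; then MeOH, NaBH4, 0 °C
Reagents that add atoms: none
Why: Asymmetric iminium-ion Michael addition, in which the acidic acylphloroglucinol (a vinylogous acid reacting through either of its two equivalent free ring carbons) attacks the Si face of the β-carbon of the cinnamaldehyde iminium ion because the CPh2OSiMe3 group blocks the Re face, setting the (S) benzylic centre, after which borohydride reduces the aldehyde (present as its lactols) to the stable open-chain alcohol while the chelated, deprotonated aryl ketone is left alone.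

Step 7
Reactants: 11 (2R)-1-{2,4,6-trihydroxy-3-[(1S)-3-hydroxy-1-phenylpropyl]phenyl}-2-methylbutan-1-one; 12 prenyl bromide (2.2 equiv)
Product: 14 3,5-dihydroxy-4-[(1S)-3-hydroxy-1-phenylpropyl]-2-[(2R)-2-methylbutanoyl]-6,6-bis(3-methylbut-2-en-1-yl)cyclohexa-2,4-dien-1-one, via mono-prenyl phenol 13 (not isolated)
Conditions: NaOMe (3.2 equiv), MeOH, −20 → 0 °C, 12 (2.2 equiv); then citric acid (aq)
Reagents that add atoms: none
Why: Alkylative dearomatisation in which the phenoxide, having only one unsubstituted ring carbon, is C-prenylated there twice in a protic medium, the second alkylation creating the quaternary carbon and the lupulone-type enol-dienone without touching either stereocentre.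

Step 8
Reactants: 14 3,5-dihydroxy-4-[(1S)-3-hydroxy-1-phenylpropyl]-2-[(2R)-2-methylbutanoyl]-6,6-bis(3-methylbut-2-en-1-yl)cyclohexa-2,4-dien-1-one
Product: 17 (4S)-5-hydroxy-6-[(2R)-2-methylbutanoyl]-8,8-bis(3-methylbut-2-en-1-yl)-4-phenyl-3,4-dihydro-2H-chromene-2,7(8H)-dione, via seco aldehyde 15 (not isolated), via lactol 16 (not isolated)
Conditions: [C5H5NH][CrO3Cl] (pyridinium chlorochromate, 3 equiv), NaOAc, powdered 4 Å molecular sieves, CH2Cl2, 0 °C → rt
Reagents that add atoms: none
Why: Oxidative lactonisation, in which the primary alcohol is oxidised to the aldehyde, the aldehyde is trapped as the six-membered lactol by the free acidic C5 enol hydroxyl (the C3 hydroxyl is tied up in the hydrogen bond to the acyl carbonyl) and the lactol is oxidised on to the enol lactone, the prenyl alkenes and both stereocentres being inert to the buffered reagent.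

**Compound list**
1 | (4R)-4-benzyl-1,3-oxazolidin-2-one | O=C1N[C@H](Cc2ccccc2)CO1 | starting material
2 | butanoyl chloride | CCCC(Cl)=O | starting material
3 | (4R)-4-benzyl-3-butanoyl-1,3-oxazolidin-2-one | CCCC(=O)N1[C@H](Cc2ccccc2)COC1=O | intermediate
4 | (4R)-4-benzyl-3-[(2R)-2-methylbutanoyl]-1,3-oxazolidin-2-one | CC[C@@H](C)C(=O)N1[C@H](Cc2ccccc2)COC1=O | intermediate
5 | (2R)-2-methylbutanoic acid | CC[C@@H](C)C(=O)O | intermediate
6 | (2R)-2-methylbutanoyl chloride | CC[C@@H](C)C(=O)Cl | intermediate
7 | phloroglucinol (benzene-1,3,5-triol) | Oc1cc(O)cc(O)c1 | starting material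
8 | (2R)-2-methyl-1-(2,4,6-trihydroxyphenyl)butan-1-one | CC[C@@H](C)C(=O)c1c(O)cc(O)cc1O | intermediate
9 | (E)-cinnamaldehyde | O=C/C=C/c1ccccc1 | starting material
10 | (3S)-3-{2,4,6-trihydroxy-3-[(2R)-2-methylbutanoyl]phenyl}-3-phenylpropanal (open form of the equilibrating lactols; not isolated) | CC[C@@H](C)C(=O)c1c(O)cc(O)c([C@@H](CC=O)c2ccccc2)c1O | intermediate
11 | (2R)-1-{2,4,6-trihydroxy-3-[(1S)-3-hydroxy-1-phenylpropyl]phenyl}-2-methylbutan-1-one | CC[C@@H](C)C(=O)c1c(O)cc(O)c([C@@H](CCO)c2ccccc2)c1O | intermediate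
12 | prenyl bromide (1-bromo-3-methylbut-2-ene) | CC(C)=CCBr | starting material
13 | (2R)-1-{2,4,6-trihydroxy-3-[(1S)-3-hydroxy-1-phenylpropyl]-5-(3-methylbut-2-en-1-yl)phenyl}-2-methylbutan-1-one (not isolated) | CC[C@@H](C)C(=O)c1c(O)c(CC=C(C)C)c(O)c([C@@H](CCO)c2ccccc2)c1O | intermediate
14 | 3,5-dihydroxy-4-[(1S)-3-hydroxy-1-phenylpropyl]-2-[(2R)-2-methylbutanoyl]-6,6-bis(3-methylbut-2-en-1-yl)cyclohexa-2,4-dien-1-one | CC[C@@H](C)C(=O)C1=C(O)C([C@@H](CCO)c2ccccc2)=C(O)C(CC=C(C)C)(CC=C(C)C)C1=O | intermediate
15 | (3S)-3-{2,6-dihydroxy-5-[(2R)-2-methylbutanoyl]-3,3-bis(3-methylbut-2-en-1-yl)-4-oxocyclohexa-1,5-dien-1-yl}-3-phenylpropanal (not isolated) | CC[C@@H](C)C(=O)C1=C(O)C([C@@H](CC=O)c2ccccc2)=C(O)C(CC=C(C)C)(CC=C(C)C)C1=O | intermediate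
16 | (4S)-2,5-dihydroxy-6-[(2R)-2-methylbutanoyl]-8,8-bis(3-methylbut-2-en-1-yl)-4-phenyl-3,4-dihydro-2H-chromen-7(8H)-one (both anomers; not isolated) | CC[C@@H](C)C(=O)C1=C(O)C2=C(OC(O)C[C@H]2c2ccccc2)C(CC=C(C)C)(CC=C(C)C)C1=O | intermediate
17 | (4S)-5-hydroxy-6-[(2R)-2-methylbutanoyl]-8,8-bis(3-methylbut-2-en-1-yl)-4-phenyl-3,4-dihydro-2H-chromene-2,7(8H)-dione | CC[C@@H](C)C(=O)C1=C(O)C2=C(OC(=O)C[C@H]2c2ccccc2)C(CC=C(C)C)(CC=C(C)C)C1=O | target

**Totals**
Total step count: 8. Longest linear sequence: 8 steps (1 → 3 → 4 → 5 → 6 → 8 → 11 → 14 → 17).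

**Three steps most likely to fail**

1. The Michael addition (step 6). A free acylphloroglucinol is an unproven donor for this catalyst: it may react slowly, add a second enal at its last free carbon, give a 2H-chromene by 1,2-addition, or give modest ee. The fallback keeps the same C–C bond but makes it at the carboxylic acid oxidation level, through an α,β-unsaturated acyl ammonium ion. Setting out from 8, (E)-cinnamic anhydride, the isothiourea catalyst HyperBTM (10 mol%, the enantiomer that gives the 4S product) and i-Pr2NEt in CH2Cl2 effect a Michael addition–lactonisation. The product is (4S)-5,7-dihydroxy-6-[(2R)-2-methylbutanoyl]-4-phenyl-3,4-dihydro-2H-chromen-2-one F1; any 8-acyl regioisomer converges in the next operation. LiBH4 in THF at 0 °C then reduces the aryl lactone, and the route is rejoined at 11.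

2. The gem-diprenylation (step 7). O-prenylation, stalling at the mono-prenyl stage 13 and over-alkylation make 30–50% a realistic yield. The fallback sets out from 11 and uses a Tsuji–Trost allylation, which is far more C-selective: Pd(PPh3)4 (5 mol%) and allyl methyl carbonate (2.2 equiv) in THF at rt. This gives 3,5-dihydroxy-4-[(1S)-3-hydroxy-1-phenylpropyl]-2-[(2R)-2-methylbutanoyl]-6,6-di(prop-2-en-1-yl)cyclohexa-2,4-dien-1-one F2. Double cross-metathesis with excess 2-methylbut-2-ene and the second-generation Grubbs catalyst (CH2Cl2, 40 °C) converts both allyl groups into prenyl groups and returns to the route at 14.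

3. The oxidative lactonisation (step 8). Hexavalent chromium may attack the enolised triketone, and the lactol may close on the C3 rather than the C5 enol oxygen, giving the isomeric lactone. The fallback brings in the carboxyl group before dearomatisation and closes the ring by dehydration instead of oxidation. Setting out from 8, lactone F1 is made as in the fallback to step 6. It is opened in 10% aqueous KOH at 0 °C to the carboxylate of (3S)-3-{2,4,6-trihydroxy-3-[(2R)-2-methylbutanoyl]phenyl}-3-phenylpropanoic acid F3. Double C-prenylation with 12 in the same solution, then acidification, gives the seco acid (3S)-3-{2,6-dihydroxy-5-[(2R)-2-methylbutanoyl]-3,3-bis(3-methylbut-2-en-1-yl)-4-oxocyclohexa-1,5-dien-1-yl}-3-phenylpropanoic acid F4. EDC·HCl with catalytic DMAP in CH2Cl2 at 0 °C then acylates the more nucleophilic free enol oxygen intramolecularly and delivers 17 directly.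

Further compounds
F1 | step 6 | (4S)-5,7-dihydroxy-6-[(2R)-2-methylbutanoyl]-4-phenyl-3,4-dihydro-2H-chromen-2-one | CC[C@@H](C)C(=O)c1c(O)cc2OC(=O)C[C@@H](c3ccccc3)c2c1O
F2 | step 7 | 3,5-dihydroxy-4-[(1S)-3-hydroxy-1-phenylpropyl]-2-[(2R)-2-methylbutanoyl]-6,6-di(prop-2-en-1-yl)cyclohexa-2,4-dien-1-one | CC[C@@H](C)C(=O)C1=C(O)C([C@@H](CCO)c2ccccc2)=C(O)C(CC=C)(CC=C)C1=O
F3 | step 8 | (3S)-3-{2,4,6-trihydroxy-3-[(2R)-2-methylbutanoyl]phenyl}-3-phenylpropanoic acid | CC[C@@H](C)C(=O)c1c(O)cc(O)c([C@@H](CC(=O)O)c2ccccc2)c1O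
F4 | step 8 | (3S)-3-{2,6-dihydroxy-5-[(2R)-2-methylbutanoyl]-3,3-bis(3-methylbut-2-en-1-yl)-4-oxocyclohexa-1,5-dien-1-yl}-3-phenylpropanoic acid | CC[C@@H](C)C(=O)C1=C(O)C([C@@H](CC(=O)O)c2ccccc2)=C(O)C(CC=C(C)C)(CC=C(C)C)C1=O
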